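(The readings come from a simulation for substances that don't exist.)

| setting | south | north-west | elm | birch |
|---|---|---|---|---|
| free monomer | 0.10 M | 0.10 M | 0.10 M | 0.10 M |
| initiator | 0.14 mol% | 0.33 mol% | 0.3 mol% | 0.1 mol% |
| impurity | 81 µM | 81 µM | 81 µM | 81 µM |
| remark | run made earlier | run made earlier |  |  |
| time |  |  | 5.0 h | 5.0 h |

- south (time / h: monomer in chains / %): 0.417: 6.9; 0.667: 13.3; 1.00: 24.2; 1.33: 33.4; 2.00: 52.2; 3.00: 70.8; 5.00: 89.9
- north-west (time / h: monomer in chains / %): 0.667: 40.7; 1.33: 76.6; 2.00: 92.6; 3.00: 98.0; 4.00: 100.5; 5.00: 99.1

(each reading ± 0.5 percentage points)

- which of the two ends with the longer chains by the average number of monomer units in a chain (chains begun, living or dead) ("neither" if they lie within 10%) (elm / birch / neither)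
- average number of monomer units in a chain (chains begun, living or dead) at the end, elm
- average number of monomer units in a chain (chains begun, living or dead) at the end, birch

- the average divides the monomer in chains by the number of chains begun, living and dead together
- the earlier runs do not show the number of chains; that part of a forecast is a guess

- I began with an easy step, the late slope of the logarithm of the monomer left, a pseudo-first-order constant: 0.531 /h in the south run and 1.72 /h in the north-west run, a ratio of 3.24, larger than the loading ratio of 2.36.
- So I assumed that each impurity removes one initiator, and called the remainder net initiator: 59.0 µM in the south run. Dividing the south slope by it gave 9000 /M/h, the turnover frequency of a living end.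
- With that frequency, the north-west slope counted 191 µM living ends out of 249 µM net initiator, a share of 76.7%.
- I took elm, with 219 µM net initiator, as near complete, since north-west read 99.1% at its end. The whole net begun gave a lower bound of 457 units per chain; the north-west share, read mid-run, gave an estimate, not a bound, of 595.
- Birch has 19.0 µM net initiator, fewer than south. Turning over for 5.0 h with no lag gave 57.5% in chains and an upper bound of 3020. Subtracting the south lag of 0.681 h, where its late line meets zero, gave 52.2% and a lower bound of 2750.
- The forecast said birch, with 335 for elm and 650 for birch, on the guess that “every initiator starts a chain and impurity kills living ones”, both below my lower bounds.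
- The flasks gave birch as the longer, with 605 for elm, above my lower bound and close to my estimate, and 2940 for birch, inside its bracket.

    free monomer + initiator → living end + monomer in chains (k = 0.00380 /M/s)
    free monomer + living end → monomer in chains + living end, rate k2*[living end]*[free monomer] (k = 2.70 /M/s)
    free monomer → decomposition product (k = 1.40 × 10⁻⁶ /s)
    initiator + impurity → spent initiator (k = 110 /M/s)

- A neighbouring flask repeats elm with 3.2 × 10⁻⁴ M of impurity, more than its initiator, so the subtraction gives −20.0 µM, yet 8.35 × 10⁻⁶ M of living end stood at 5.00 h. The turnover frequency applied to those ends for 5.0 h, with no lag, gives 31.3% in chains and 3750 units per chain. The flask held 32.7% in chains, at 3920 units per chain.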